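**Strategy.** The tether between ring A (acetoxy-bearing) and ring B is cut at the allylic bond C9–C10, next to the (Z)-C8=C9 olefin (tether numbered from ring A). A Zweifel olefination joins an (E)-alkenyl pinacol boronate (C1–C9 plus one ring) with a primary alkyllithium (C10–C16 plus the other ring): 1,2-metallate shift and anti deiodoboration make the C9–C10 bond and the (Z)-olefin in one operation, with inversion of the olefin geometry. The step exploits the (Z)-olefin with its two equal heptamethylene arms and the equivalence of the four ring oxygens: both partners come from one iodide, and the target is the only mono-acetate of the symmetric tetraphenol.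

Key step: step 4

Remark: before the acetate is installed the two rings, and with them the bonds C7–C8 and C9–C10, are equivalent by symmetry, so the bond made in step 4 is the C9–C10 bond of the target whichever ring is acetylated in step 6; 1,7-diiodoheptane is taken as a commercial starting material.

**Step 1**
Reactants: 1 1-bromo-3,5-dimethoxybenzene; 2 1,7-diiodoheptane
Product: 4 1-(7-iodoheptyl)-3,5-dimethoxybenzene, via aryl Grignard reagent 3 (not isolated)
Conditions: Mg, THF, reflux; then 2 (4 equiv), Li2CuCl4 (3 mol%), THF, −20 °C to rt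
Reagents that add atoms: none
Why: Li2CuCl4-catalysed Grignard cross-coupling (Kochi coupling) of the aryl Grignard reagent with a primary alkyl iodide should give the mono-arylated chain, the excess of the symmetrical diiodide holding back double arylation.

**Step 2**
Reactants: 4 1-(7-iodoheptyl)-3,5-dimethoxybenzene
Product: 5 1,3-dimethoxy-5-(non-8-yn-1-yl)benzene
Conditions: LiC≡CH·H2NCH2CH2NH2 (1.5 equiv), DMSO, 15 °C to rt
Reagents that add atoms: lithium acetylide ethylenediamine complex, [Li+].[C-]#C.NCCN
Why: SN2 alkylation of lithium acetylide by the unhindered primary iodide in DMSO should give the terminal alkyne and leave the aryl methyl ethers untouched.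

**Step 3**
Reactants: 5 1,3-dimethoxy-5-(non-8-yn-1-yl)benzene
Product: 6 2-[(E)-9-(3,5-dimethoxyphenyl)non-1-en-1-yl]-4,4,5,5-tetramethyl-1,3,2-dioxaborolane
Conditions: HBpin (1.2 equiv), Cp2ZrHCl (5 mol%), Et3N (10 mol%), neat, 60 °C
Reagents that add atoms: pinacolborane, CC1(C)OBOC1(C)C
Why: Cp2ZrHCl-catalysed hydroboration of a terminal alkyne with pinacolborane is a syn, anti-Markovnikov addition and should give the (E)-1-alkenyl boronate as a single regio- and stereoisomer.

**Step 4**
Reactants: 4 1-(7-iodoheptyl)-3,5-dimethoxybenzene; 6 2-[(E)-9-(3,5-dimethoxyphenyl)non-1-en-1-yl]-4,4,5,5-tetramethyl-1,3,2-dioxaborolane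
Product: 10 (Z)-1,16-bis(3,5-dimethoxyphenyl)hexadec-8-ene, via alkyllithium 7 (not isolated), via lithium boronate complex 8 (not isolated), via anti beta-iodoalkyl boronate 9 (not isolated)
Conditions: 4, t-BuLi (2.0 equiv), Et2O/pentane, −78 °C; then 6, THF, −78 °C; I2 (1.2 equiv), THF, −78 °C; NaOMe (3 equiv), MeOH, −78 °C to rt
Reagents that add atoms: none
Why: Zweifel olefination in its alkenyl boronate plus alkyllithium form: iodine–lithium exchange turns 4 into the primary alkyllithium 7, which adds to the boron of 6 to give boronate complex 8. Iodine forms an iodonium ion on the electron-rich alkenyl boronate and the heptyl group migrates from boron to the adjacent olefinic carbon anti to the departing iodine, which makes the C9–C10 bond, and methoxide then triggers anti elimination of boron and iodine from 9. Two stereospecific anti events on an (E)-olefin should give the (Z)-C8=C9 olefin, so the geometry is controlled by the E configuration of 6 set in the syn hydroboration, and the two stereocentres of 9 are transient and vanish in the elimination. No ring is closed. The step needs migration of the alkyl group in preference to the pinacol oxygens, secured because carbon ligands of a four-coordinate boronate migrate far more readily than alkoxy ligands, and attack of iodine at the boronate olefin in preference to the dimethoxyarenes, secured by the high nucleophilicity of the ate complex at −78 °C and a near-stoichiometric amount of iodine. The closest known reaction type is the iodine-induced 1,2-metallate rearrangement of alkenyl boronate complexes followed by base-induced deiodoboration.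

**Step 5**
Reactants: 10 (Z)-1,16-bis(3,5-dimethoxyphenyl)hexadec-8-ene
Product: 11 5,5'-[(8Z)-hexadec-8-ene-1,16-diyl]bis(benzene-1,3-diol)
Conditions: MeMgI (12 equiv), Et2O removed, neat, 160 °C; then aq NH4Cl
Reagents that add atoms: none
Why: Grignard fusion cleavage of aryl methyl ethers (O-demethylation to the magnesium phenoxide with loss of ethane) needs neither Lewis nor protic acid, so the isolated (Z)-olefin should neither add HX nor isomerise.

**Step 6**
Reactants: 11 5,5'-[(8Z)-hexadec-8-ene-1,16-diyl]bis(benzene-1,3-diol)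
Product: 12 Oncostemonol B, 3-hydroxy-5-[(8Z)-16-(3,5-dihydroxyphenyl)hexadec-8-en-1-yl]phenyl acetate
Conditions: Ac2O (0.5 equiv, slow addition), pyridine, THF, −20 to 0 °C; recovered 11 recycled
Reagents that add atoms: acetic anhydride, CC(=O)OC(C)=O
Why: Base-mediated O-acetylation of a phenol: the four hydroxyl groups of 11 are equivalent by symmetry, so every mono-acetate is 12, and a sub-stoichiometric amount of anhydride added slowly should keep over-acetylation low while unreacted 11 is recovered.

**Compound list**

1 | 1-bromo-3,5-dimethoxybenzene | COc1cc(Br)cc(OC)c1 | starting material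
2 | 1,7-diiodoheptane | ICCCCCCCI | starting material
3 | (3,5-dimethoxyphenyl)magnesium bromide, formed in the flask | COc1cc([Mg]Br)cc(OC)c1 | intermediate
4 | 1-(7-iodoheptyl)-3,5-dimethoxybenzene | COc1cc(CCCCCCCI)cc(OC)c1 | intermediate
5 | 1,3-dimethoxy-5-(non-8-yn-1-yl)benzene | COc1cc(CCCCCCCC#C)cc(OC)c1 | intermediate
6 | 2-[(E)-9-(3,5-dimethoxyphenyl)non-1-en-1-yl]-4,4,5,5-tetramethyl-1,3,2-dioxaborolane | COc1cc(CCCCCCC/C=C/B2OC(C)(C)C(C)(C)O2)cc(OC)c1 | intermediate
7 | [7-(3,5-dimethoxyphenyl)heptyl]lithium, formed in the flask | [Li]CCCCCCCc1cc(OC)cc(OC)c1 | intermediate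
8 | lithium [(E)-9-(3,5-dimethoxyphenyl)non-1-en-1-yl][7-(3,5-dimethoxyphenyl)heptyl](pinacolato)borate, formed in the flask | [Li+].COc1cc(CCCCCCC/C=C/[B-]2(CCCCCCCc3cc(OC)cc(OC)c3)OC(C)(C)C(C)(C)O2)cc(OC)c1 | intermediate
9 | 2-[(8S*,9S*)-1,16-bis(3,5-dimethoxyphenyl)-8-iodohexadecan-9-yl]-4,4,5,5-tetramethyl-1,3,2-dioxaborolane, racemic anti adduct, one enantiomer drawn, formed in the flask | COc1cc(CCCCCCC[C@H](I)[C@@H](B2OC(C)(C)C(C)(C)O2)CCCCCCCc2cc(OC)cc(OC)c2)cc(OC)c1 | intermediate
10 | (Z)-1,16-bis(3,5-dimethoxyphenyl)hexadec-8-ene | COc1cc(CCCCCCC/C=C\CCCCCCCc2cc(OC)cc(OC)c2)cc(OC)c1 | intermediate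
11 | 5,5'-[(8Z)-hexadec-8-ene-1,16-diyl]bis(benzene-1,3-diol) | Oc1cc(O)cc(CCCCCCC/C=C\CCCCCCCc2cc(O)cc(O)c2)c1 | intermediate
12 | Oncostemonol B, 3-hydroxy-5-[(8Z)-16-(3,5-dihydroxyphenyl)hexadec-8-en-1-yl]phenyl acetate | CC(=O)Oc1cc(O)cc(CCCCCCC/C=C\CCCCCCCc2cc(O)cc(O)c2)c1 | target

**Step count.** Total: 6 steps. Longest linear sequence: 6 steps (1 → 4 → 5 → 6 → 10 → 11 → 12); iodide 4 is used twice, in step 2 and in step 4.

**Steps most likely to fail**

Step 4. The alkyllithium may be lost by protonation or Wurtz coupling before it reaches boron, and iodination of the electron-rich rings may compete with iodination of the boronate olefin. The fallback sets out from 5 and 4 and returns at 10. Deprotonation of 5 with n-BuLi (THF, −78 °C) gives the lithium alkynide F1, which is alkylated with 4 (THF/DMPU, −78 °C to rt) to 1,16-bis(3,5-dimethoxyphenyl)hexadec-8-yne F2; the same C9–C10 bond is thus made by SN2 displacement at the alkyne oxidation level. Semihydrogenation of F2 (H2, Lindlar catalyst, that is Pd on CaCO3 poisoned with Pb(OAc)2, quinoline, EtOAc, rt) should then give 10 by syn delivery of hydrogen.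

Step 5. Cleavage of the four methyl ethers may stall in the heterogeneous magnesium phenoxide melt, and material may decompose at 160 °C. The fallback sets out from 4 and returns at 11; it exchanges the methyl ethers for acid-labile methoxymethyl ethers before any unsaturation is present. BBr3 (CH2Cl2, −78 to 0 °C) converts 4 into 5-(7-iodoheptyl)benzene-1,3-diol F3, and MOMCl with i-Pr2NEt (CH2Cl2) gives 1-(7-iodoheptyl)-3,5-bis(methoxymethoxy)benzene F4. Steps 2 to 4 are then repeated in this series. Lithium acetylide ethylenediamine complex in DMSO gives 1,3-bis(methoxymethoxy)-5-(non-8-yn-1-yl)benzene F5, and Cp2ZrHCl-catalysed hydroboration with pinacolborane gives the (E)-alkenyl pinacol boronate F6. The Zweifel olefination of F6 with {7-[3,5-bis(methoxymethoxy)phenyl]heptyl}lithium F7 (from F4 and t-BuLi) passes through the lithium boronate complex F8 and the anti beta-iodoalkyl boronate F9 to (Z)-1,16-bis[3,5-bis(methoxymethoxy)phenyl]hexadec-8-ene F10. Acetal cleavage (HCl, MeOH, 40 °C) should release 11 under conditions that leave the (Z)-olefin alone.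

Step 6. All four hydroxyls react at the same rate, so over-acetylation is statistical, and base-mediated acetyl transfer between phenols during work-up may blur the product distribution further. The fallback sets out from 11 and returns at 12; it approaches the mono-acetate from the fully acetylated side under neutral enzymatic conditions. Ac2O with pyridine and DMAP gives the tetraacetate F11. Alcoholysis with immobilised Candida antarctica lipase B and n-BuOH in MTBE should first remove one acetate from each ring, via the triacetate F12, because the second acetate of a ring sits on a more electron-rich hydroxyphenyl ester and is cleaved more slowly; this gives the bis(monoacetate) F13. Continued alcoholysis of isolated F13 to partial conversion should then give 12 in a mixture of only three components (F13, 12 and 11) that differ by one free hydroxyl each; F13 is resubjected and 11 is re-acetylated.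

**Further compounds**

F1 | step 4 | [9-(3,5-dimethoxyphenyl)non-1-yn-1-yl]lithium | [Li]C#CCCCCCCCc1cc(OC)cc(OC)c1
F2 | step 4 | 1,16-bis(3,5-dimethoxyphenyl)hexadec-8-yne | COc1cc(CCCCCCCC#CCCCCCCCc2cc(OC)cc(OC)c2)cc(OC)c1
F3 | step 5 | 5-(7-iodoheptyl)benzene-1,3-diol | Oc1cc(O)cc(CCCCCCCI)c1
F4 | step 5 | 1-(7-iodoheptyl)-3,5-bis(methoxymethoxy)benzene | COCOc1cc(CCCCCCCI)cc(OCOC)c1
F5 | step 5 | 1,3-bis(methoxymethoxy)-5-(non-8-yn-1-yl)benzene | COCOc1cc(CCCCCCCC#C)cc(OCOC)c1
F6 | step 5 | 2-{(E)-9-[3,5-bis(methoxymethoxy)phenyl]non-1-en-1-yl}-4,4,5,5-tetramethyl-1,3,2-dioxaborolane | COCOc1cc(CCCCCCC/C=C/B2OC(C)(C)C(C)(C)O2)cc(OCOC)c1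
F7 | step 5 | {7-[3,5-bis(methoxymethoxy)phenyl]heptyl}lithium | [Li]CCCCCCCc1cc(OCOC)cc(OCOC)c1
F8 | step 5 | lithium {(E)-9-[3,5-bis(methoxymethoxy)phenyl]non-1-en-1-yl}{7-[3,5-bis(methoxymethoxy)phenyl]heptyl}(pinacolato)borate | [Li+].COCOc1cc(CCCCCCC/C=C/[B-]2(CCCCCCCc3cc(OCOC)cc(OCOC)c3)OC(C)(C)C(C)(C)O2)cc(OCOC)c1
F9 | step 5 | 2-{(8S*,9S*)-1,16-bis[3,5-bis(methoxymethoxy)phenyl]-8-iodohexadecan-9-yl}-4,4,5,5-tetramethyl-1,3,2-dioxaborolane, racemic anti adduct | COCOc1cc(CCCCCCC[C@H](I)[C@@H](B2OC(C)(C)C(C)(C)O2)CCCCCCCc2cc(OCOC)cc(OCOC)c2)cc(OCOC)c1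
F10 | step 5 | (Z)-1,16-bis[3,5-bis(methoxymethoxy)phenyl]hexadec-8-ene | COCOc1cc(CCCCCCC/C=C\CCCCCCCc2cc(OCOC)cc(OCOC)c2)cc(OCOC)c1
F11 | step 6 | (8Z)-hexadec-8-ene-1,16-diylbis(benzene-5,1,3-triyl) tetraacetate | CC(=O)Oc1cc(OC(C)=O)cc(CCCCCCC/C=C\CCCCCCCc2cc(OC(C)=O)cc(OC(C)=O)c2)c1
F12 | step 6 | 5-[(8Z)-16-(3-acetoxy-5-hydroxyphenyl)hexadec-8-en-1-yl]-1,3-phenylene diacetate | CC(=O)Oc1cc(O)cc(CCCCCCC/C=C\CCCCCCCc2cc(OC(C)=O)cc(OC(C)=O)c2)c1
F13 | step 6 | (8Z)-hexadec-8-ene-1,16-diylbis(5-hydroxy-3,1-phenylene) diacetate | CC(=O)Oc1cc(O)cc(CCCCCCC/C=C\CCCCCCCc2cc(O)cc(OC(C)=O)c2)c1
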